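## Structural features

1. The target is a flavanone. The phloroglucinol-type ring A is fused through C4a–C8a to the dihydropyranone ring C (O1, C2, C3, C4=O), and C2 carries ring B (2'-OMe, 4'-OH).
2. All six positions of ring A differ: O1 at C8a, the acyl carbon C4 at C4a, OMe at C5, H at C6, free OH at C7 and a C10 lavandulyl chain at C8.
3. The chain is numbered C1'' (benzylic CH2), C2'' (methine), C3''H2–C4''H=C5''Me2 (prenyl arm) and C8''(=C9''H2)C10''H3 (isopropenyl arm); it is bound to C8 through a saturated CH2, so the arene is homoallylic and the usual prenylation devices (allyl cation, aromatic Claisen or Claisen–Cope shift) cannot deliver it.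
4. The two stereocentres, C2 (S) and C2'' (R), are not neighbours: five bonds (C2–O1–C8a–C8–C1''–C2'') separate them, no relay is possible, and each needs its own control element.
5. C2'' is the harder one, because its three carbon ligands are similar in size and both flanking alkenes end in non-stereogenic termini (=C9''H2, =C5''Me2), which rules out chirality transfer by any [3,3] shift; C2 is the fragile one, because base or strong acid opens ring C to the 2'-hydroxychalcone (retro-oxa-Michael) and scrambles it.
6. The two electron-rich alkenes are also fragile: under Brønsted acid they cyclise onto the free 7-OH to give 2,2-dimethylchromans, and they forbid hydrogenolysis.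
7. The real difficulty is therefore the ensemble C8–C1''–C2'': a non-allylic aryl–CH2 bond at one defined position of ring A, next to an isolated stereocentre.
8. The key step exploits three features of this region: C1''–C2''–C8'' is the β-, α- and carbonyl-carbon pattern of a ketone once C8''=C9''H2 is read as C8''=O; C8 is ortho to two oxygens and para to a third, so it is a strong carbon nucleophile; and before O5 is methylated, the acetyl-bearing ring A has a mirror plane through C4a and C7 that makes C6 and C8 the same position.

## Logic of the disconnections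

**18 ⇒ 16 (through 17).**
- Bonds cut: O7–CH2 and O4'–CH2 of two methoxymethyl acetals.
- Reason: both phenols must be masked against base, ylide and organorhodium species, and the 7-OH must not be free beside the alkenes whenever acid is present.
- Gain: none in skeleton, but the last step becomes a pure unmasking.
- Demand: the cleavage must run in a medium that neither protonates alkenes nor forms the C3 enolate.

**16 ⇒ 10 + 15.**
- Bond cut: C2–C1'.
- Reason: cutting here, and not at O1–C2, lets C2 arise in an irreversible, catalyst-controlled C–C bond formation on a flat, already closed ring C, so the chalcone equilibrium never enters.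
- Gain: the C2 stereocentre and the whole of ring B are removed, and the route becomes convergent.
- Demand: facial selectivity must come from the ligand alone (C2'' is too far away to help or hinder), in a near-neutral medium.

**10 ⇒ 8 (through 9).**
- Bonds cut: O1–C2 and C2=C3.
- Reason: C2 is a single carbon at the formate oxidation level and can be clipped onto the acetyl CH3 and the neighbouring phenol.
- Gain: ring C is removed and a simple acetophenone remains.
- Demand: ring closure under an acid too weak to protonate the side-chain alkenes.

**8 ⇒ 7.**
- Bond cut: O5–CH3.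
- Reason: removing this methyl group takes away the element that makes the two ortho hydroxyls of ring A constitutionally different in origin.
- Gain: the ring A precursor becomes symmetric one step further back.
- Demand: the forward methylation must choose O5 (flanked by H6) over the hydroxyl that becomes O1 (flanked by C1''H2).

**7 ⇒ 6.**
- Bond cut: C8''=C9''.
- Reason: the isopropenyl group is read as a masked acetyl group, which places C2'' α and C1'' β to a carbonyl.
- Gain: a polar retron for the next cut.
- Demand: the methylenation must not enolise the ketone towards C2'', and it must leave the aryl ketone alone.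

**6 ⇒ 4 + 2 (through 5; key disconnection).**
- Bonds cut: C8–C1'' and C2''–H.
- Reason: the chain is not attached as a ready-made C10 electrophile. Ring A adds as a carbon nucleophile to the CH2 terminus of an α-branched vinyl ketone, and the stereocentre is written by the proton that follows.
- Gain: the aryl–CH2 bond, the C8/C6 site problem (removed by the symmetry of 4) and the C2'' stereocentre are all settled in one operation. The precursors are an achiral C9 enone and a symmetric arene.
- Demand: an enantioselective protonation under catalyst control, faster than any uncatalysed addition.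
- In one sentence: C8–C1'' and C2'' arise together when symmetric 4 adds to iminium-activated 2 and the resulting enamine is protonated enantioselectively. This sentence does not fit the chalcone/lavandulyl halide route.

**2 ⇒ 1.**
- Bond cut: C1''=C2''.
- Reason: C1'' is a one-carbon unit at the formaldehyde level, placed on the more substituted α-carbon of a bulk methyl ketone that already holds the prenyl arm, C2'', C8'' and C10''.
- Gain: a commodity starting material.
- Demand: attack at the CH2 and not at the CH3 side of the ketone.

**4 ⇒ 3.**
- Bond cut: O7–CH2 (acetal).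
- Reason: masking only the hydroxyl para to the acetyl group keeps the mirror plane.
- Gain: a commercial triphenol.
- Demand: mono-alkylation at the one hydroxyl that is not hydrogen-bonded.

**15 ⇒ 12 ⇒ 11 (through 13 and 14).**
- Bonds cut: C1'–B, then O4'–CH2.
- Reason: the bromide marks C1' of ring B unambiguously.
- Gain: a commercial bromophenol.
- Demand: halogen–metal exchange faster than directed ortho-metalation, and a gentle hydrolysis of an electron-rich boronate.

## Other disconnections considered

**Alternative 1:** (the first that comes to mind)
- Cut: O1–C2, C2–C3 and C8–C1''.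
- Forward: ring A is alkylated with the intact, separately resolved (S)-lavandulyl bromide A2. A Claisen–Schmidt condensation then gives the 2'-hydroxychalcone A1, which closes by 6-endo-trig oxa-Michael addition.
- Grounds against:
  - A2 is a β-branched, non-allylic primary halide, so SN2 attack by a hindered aryl-metal or ambident phenoxide is slow, and O-alkylation competes.
  - Its stereocentre costs a separate sequence.
  - The site of attack on ring A must be enforced by extra protecting-group work.
  - The closure of A1 is reversible, so it delivers both C2 epimers, which differ only at a centre five bonds away from the other and are hard to separate.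
- The chosen plan makes the same C8–C1'' bond from a C–H position, without a leaving group on a neopentyl-like carbon, and never passes through an equilibrating chalcone.

**Alternative 2:**
- Cut: C2''–C3''.
- Forward: in imitation of the plant dimethylallyltransferase, a dimethylallyl cation equivalent is attacked by the C2''=C8'' double bond of the 8-prenylflavanone A3, and C9'' loses a proton.
- Grounds against:
  - Outside an enzyme pocket, C6 and the phenolic oxygens of A3 are better nucleophiles than a trisubstituted alkene.
  - The tertiary cation at C8'' sits in a six-membered-ring relationship to O7, so it should be intercepted to the 2,2-dimethylchroman A4 faster than it loses a proton.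
  - Nothing differentiates the two faces of C2''.
  - The Lewis or Brønsted acid that is needed threatens C2.
- The chosen plan keeps the biosynthetic idea of growing the chain on the ring, but replaces the cation by an enamine whose fate (protonation) is the stereodefining event.

**Alternative 3:**
- Cut C2''–C3'' and reconnect C9''–C5'' (retro-Cope).
- Forward: the isomeric, easier 8-[(2E)-3,5,5-trimethylhepta-2,6-dienyl] skeleton A5, an ordinary allyl arene, is made first. A [3,3] shift then turns it into the lavandulyl skeleton, driven by loss of the quaternary carbon and gain of a trisubstituted alkene.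
- Grounds against:
  - Both sp3 carbons of the 1,5-diene in A5 (C9''H2 and C5''Me2) are non-stereogenic, so there is no chirality to transfer. C2'' would depend on an enantioselective Cope rearrangement of an unactivated acyclic diene, for which no dependable control element exists.
  - The thermal variant needs temperatures at which the phenol/alkene pair and the acetal are at risk.
  - The C10 allylic electrophile for A5 takes several steps and still leaves the C6/C8 question open.
- The chosen plan is shorter and addresses the stereocentre directly.

Key step: step 3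

Assumption: the sense of induction of the chiral catalyst of step 9 is taken as drawn, and since it is available in both mirror-image forms, the other enantiomer is used if the sense is opposite; the catalyst of step 3, also available in both forms, is used as the enantiomer that delivers the drawn configuration; ring A is numbered as in the flavanone throughout (acetophenone C1, C2, C3, C4, C5, C6 = flavanone C4a, C8a, C8, C7, C6, C5).

## Route

Step 1
Reactants: 1 6-methylhept-5-en-2-one
Product: 2 6-methyl-3-methylidenehept-5-en-2-one
Conditions: (CH2O)n (2 equiv), i-Pr2NH·TFA (1 equiv), TFA (10 mol %), THF, reflux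
Reagents that add atoms: paraformaldehyde (as formaldehyde), C=O
Why: Mannich condensation followed by β-elimination of the amine (direct α-methylenation); under the acidic, equilibrating conditions the more substituted enol (C3) of the methyl ketone reacts, and the buffered ammonium trifluoroacetate is too weak an acid to touch the trisubstituted alkene. Compound 2 is used at once because α-methylene ketones dimerise on standing.

Step 2
Reactants: 3 1-(2,4,6-trihydroxyphenyl)ethanone
Product: 4 1-[2,6-dihydroxy-4-(methoxymethoxy)phenyl]ethanone
Conditions: MOMCl (1.0 equiv), i-Pr2NEt (1.2 equiv), THF/CH2Cl2, 0 °C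
Reagents that add atoms: chloromethyl methyl ether, COCCl
Why: Williamson-type O-alkylation; the 4-OH (future O7) is the most acidic hydroxyl and the only one never hydrogen-bonded to the acetyl group, so one equivalent of electrophile goes there. The product keeps the mirror plane through C4a and C7.

Step 3
Reactants: 4 1-[2,6-dihydroxy-4-(methoxymethoxy)phenyl]ethanone; 2 6-methyl-3-methylidenehept-5-en-2-one
Product: 6 (3R)-3-{[3-acetyl-2,4-dihydroxy-6-(methoxymethoxy)phenyl]methyl}-6-methylhept-5-en-2-one, via catalyst-bound Z-enamine 5 (not isolated)
Conditions: t-BuCH(NH2)CH2NEt2·TfOH (20 mol %, its enantiomer chosen for (3R)-6), 3-NO2C6H4CO2H (20 mol %), 4 (1.5 equiv), CHCl3, 0 °C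
Reagents that add atoms: none
Why: Proposed new method: the primary amine of the catalyst condenses with the ketone of 2 (iminium activation), and C8 of 4 (ortho to two oxygens, para to the third) attacks the unsubstituted terminal CH2 in a Friedel–Crafts-type conjugate addition that forms C8–C1'' and, after rearomatisation, leaves the secondary enamine 5. C-protonation of 5 at C2'' by the diethylammonium arm of the same catalyst molecule, followed by hydrolysis of the resulting iminium ion, releases 6 and the catalyst. The closest known reaction type is the chiral primary-amine-catalysed Friedel–Crafts conjugate addition/enantioselective enamine protonation of indoles with α-substituted vinyl ketones and acroleins; what is new is an acylphloroglucinol as the π-nucleophile. No ring is closed in this step. The only new stereocentre, C2'', is set in the protonation and not in the C–C bond formation, and two elements control it: the Z geometry of 5, in which the bulky arylmethyl group lies cis to the small N–H and not to C10''H3, and the intramolecular delivery of the proton from the ammonium group, which the tert-butyl-bearing stereocentre of the catalyst holds over one face of the enamine. Site selectivity needs no control because C6 and C8 of 4 are equivalent by symmetry, and a second alkylation is held back by the excess of 4 and by the added bulk in 6. Chemoselectivity rests on the much higher electrophilicity of the iminium ion compared with free 2, which should let the catalysed path outrun the racemic addition of the phenol(ate), on the reversibility of O-attack, and on the inertness of the hydrogen-bonded, di-ortho-substituted aryl ketone of 4 towards the amine. The α-branched ketone 6 should condense with the catalyst far more slowly than 2 and then enolise towards C10''H3, so C2'' should not erode once it is set.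

Step 4
Reactants: 6 (3R)-3-{[3-acetyl-2,4-dihydroxy-6-(methoxymethoxy)phenyl]methyl}-6-methylhept-5-en-2-one
Product: 7 1-{2,6-dihydroxy-4-(methoxymethoxy)-3-[(2R)-5-methyl-2-(prop-1-en-2-yl)hex-4-en-1-yl]phenyl}ethanone
Conditions: Ph3PCH3Br (4.2 equiv), KOt-Bu (4.0 equiv), THF, 0 °C; then 6, 0 °C to rt; aq NH4Cl
Reagents that add atoms: methyltriphenylphosphonium bromide, C[P+](c1ccccc1)(c1ccccc1)c1ccccc1.[Br-]
Why: Wittig methylenation; two equivalents of ylide deprotonate the phenols, which turns the hindered aryl ketone into an inert vinylogous carboxylate, so only the aliphatic methyl ketone reacts. The slight deficit of base leaves no free alkoxide, and the ylide is too weak a base to enolise the ketone towards C2'', so the configuration should be kept; after this step C2'' is no longer next to a carbonyl group.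

Step 5
Reactants: 7 1-{2,6-dihydroxy-4-(methoxymethoxy)-3-[(2R)-5-methyl-2-(prop-1-en-2-yl)hex-4-en-1-yl]phenyl}ethanone
Product: 8 1-{2-hydroxy-6-methoxy-4-(methoxymethoxy)-3-[(2R)-5-methyl-2-(prop-1-en-2-yl)hex-4-en-1-yl]phenyl}ethanone
Conditions: MeI (1.05 equiv), K2CO3 (1.1 equiv), acetone, rt
Reagents that add atoms: iodomethane, CI
Why: Williamson ether synthesis; O5 is flanked by H6, whereas the other hydroxyl is wedged between the acetyl group and the branched C1''H2 group and is pushed into the hydrogen bond to C=O, so the less hindered oxygen should react. After the first methylation the remaining hydroxyl is fully chelated and the reaction should stop.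

Step 6
Reactants: 8 1-{2-hydroxy-6-methoxy-4-(methoxymethoxy)-3-[(2R)-5-methyl-2-(prop-1-en-2-yl)hex-4-en-1-yl]phenyl}ethanone
Product: 10 5-methoxy-7-(methoxymethoxy)-8-[(2R)-5-methyl-2-(prop-1-en-2-yl)hex-4-en-1-yl]-4H-chromen-4-one, via E-enaminone 9 (not isolated)
Conditions: DMF-DMA (3 equiv), toluene, 95 °C; evaporate; AcOH, 60 °C
Reagents that add atoms: N,N-dimethylformamide dimethyl acetal, COC(OC)N(C)C
Why: Condensation of the acetyl CH3 with the amide acetal gives 9; in warm acetic acid the phenol adds to the β-carbon and dimethylamine leaves (6-endo-trig addition–elimination), which is the standard enaminone route to chromones. Acetic acid is too weak to protonate the alkenes or to cleave the aryl MOM ether.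

Step 7
Reactants: 11 4-bromo-3-methoxyphenol
Product: 12 1-bromo-2-methoxy-4-(methoxymethoxy)benzene
Conditions: MOMCl (1.2 equiv), i-Pr2NEt (1.5 equiv), CH2Cl2, 0 °C to rt
Reagents that add atoms: chloromethyl methyl ether, COCCl
Why: Williamson-type O-alkylation of the only hydroxyl group; the same acetal as on ring A allows one common deprotection.

Step 8
Reactants: 12 1-bromo-2-methoxy-4-(methoxymethoxy)benzene
Product: 15 [2-methoxy-4-(methoxymethoxy)phenyl]boronic acid, via aryllithium 13 (not isolated), via lithium aryltriisopropoxyborate 14 (not isolated)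
Conditions: n-BuLi (1.05 equiv), THF, −78 °C; B(Oi-Pr)3 (1.5 equiv), −78 °C to rt; 1 M HCl to pH 5–6, 0 °C
Reagents that add atoms: triisopropyl borate, CC(C)OB(OC(C)C)OC(C)C; water, O
Why: Bromine–lithium exchange at −78 °C is faster than ortho-lithiation next to the acetal, so boron ends up at C1' only; borate quench and hydrolysis is the standard boronic acid synthesis. The short, cold, weakly acidic work-up limits protodeboronation of the electron-rich ring and spares the MOM ether.

Step 9
Reactants: 10 5-methoxy-7-(methoxymethoxy)-8-[(2R)-5-methyl-2-(prop-1-en-2-yl)hex-4-en-1-yl]-4H-chromen-4-one; 15 [2-methoxy-4-(methoxymethoxy)phenyl]boronic acid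
Product: 16 (2S)-5-methoxy-2-[2-methoxy-4-(methoxymethoxy)phenyl]-7-(methoxymethoxy)-8-[(2R)-5-methyl-2-(prop-1-en-2-yl)hex-4-en-1-yl]-2,3-dihydro-4H-chromen-4-one
Conditions: [RhCl(C2H4)2]2 (2.5 mol %), (S)-MeO-F12-BIPHEP (5.5 mol %), KOH (10 mol %), 15 (3 equiv), toluene/H2O 10:1, 30 °C
Reagents that add atoms: none
Why: Hayashi–Miyaura reaction (rhodium-catalysed asymmetric 1,4-addition of an arylboronic acid), a known entry to flavanones from chromones; the aryl–rhodium species adds to C2 from the face left open by the biaryl bisphosphine, and water protonates the oxa-π-allyl rhodium at C3. C2 is set by the ligand alone, since C2'' is five bonds away; unactivated alkenes are not carbometalated, and the nearly neutral medium should keep ring C closed.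

Step 10
Reactants: 16 (2S)-5-methoxy-2-[2-methoxy-4-(methoxymethoxy)phenyl]-7-(methoxymethoxy)-8-[(2R)-5-methyl-2-(prop-1-en-2-yl)hex-4-en-1-yl]-2,3-dihydro-4H-chromen-4-one
Product: 18 (2S)-2'-methoxykurarinone, via bis(trimethylsilyl) ether 17 (not isolated)
Conditions: TMSOTf (4 equiv), 2,2'-bipyridyl (6 equiv), MeCN, 0 °C to rt; then H2O
Reagents that add atoms: none
Why: Silyl triflate/bipyridyl cleavage of aromatic MOM ethers: the acetal is silylated, bipyridyl takes over the CH2OMe group as a pyridinium salt, and the aryl silyl ethers of 17 hydrolyse on addition of water. The medium stays weakly basic and free of strong acid, so the alkenes are not protonated next to the emerging 7-OH and no C3 enolate forms; both stereocentres should stay untouched.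

## Compound list

1 | 6-methylhept-5-en-2-one | CC(=O)CCC=C(C)C | starting material
2 | 6-methyl-3-methylidenehept-5-en-2-one | CC(=O)C(=C)CC=C(C)C | intermediate
3 | 1-(2,4,6-trihydroxyphenyl)ethanone | CC(=O)c1c(O)cc(O)cc1O | starting material
4 | 1-[2,6-dihydroxy-4-(methoxymethoxy)phenyl]ethanone | CC(=O)c1c(O)cc(OCOC)cc1O | intermediate
5 | Z-enamine of 6 with N1,N1-diethyl-3,3-dimethylbutane-1,2-diamine (not isolated; configuration of the diamine not encoded in the SMILES) | C/C(NC(C(C)(C)C)CN(CC)CC)=C(\CC=C(C)C)Cc1c(O)c(C(C)=O)c(O)cc1OCOC | intermediate
6 | (3R)-3-{[3-acetyl-2,4-dihydroxy-6-(methoxymethoxy)phenyl]methyl}-6-methylhept-5-en-2-one | CC(=O)[C@H](CC=C(C)C)Cc1c(O)c(C(C)=O)c(O)cc1OCOC | intermediate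
7 | 1-{2,6-dihydroxy-4-(methoxymethoxy)-3-[(2R)-5-methyl-2-(prop-1-en-2-yl)hex-4-en-1-yl]phenyl}ethanone | C=C(C)[C@H](CC=C(C)C)Cc1c(O)c(C(C)=O)c(O)cc1OCOC | intermediate
8 | 1-{2-hydroxy-6-methoxy-4-(methoxymethoxy)-3-[(2R)-5-methyl-2-(prop-1-en-2-yl)hex-4-en-1-yl]phenyl}ethanone | C=C(C)[C@H](CC=C(C)C)Cc1c(O)c(C(C)=O)c(OC)cc1OCOC | intermediate
9 | (2E)-3-(dimethylamino)-1-{2-hydroxy-6-methoxy-4-(methoxymethoxy)-3-[(2R)-5-methyl-2-(prop-1-en-2-yl)hex-4-en-1-yl]phenyl}prop-2-en-1-one (not isolated) | C=C(C)[C@H](CC=C(C)C)Cc1c(O)c(C(=O)/C=C/N(C)C)c(OC)cc1OCOC | intermediate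
10 | 5-methoxy-7-(methoxymethoxy)-8-[(2R)-5-methyl-2-(prop-1-en-2-yl)hex-4-en-1-yl]-4H-chromen-4-one | C=C(C)[C@H](CC=C(C)C)Cc1c(OCOC)cc(OC)c2c1OC=CC2=O | intermediate
11 | 4-bromo-3-methoxyphenol | COc1cc(O)ccc1Br | starting material
12 | 1-bromo-2-methoxy-4-(methoxymethoxy)benzene | COCOc1ccc(Br)c(OC)c1 | intermediate
13 | [2-methoxy-4-(methoxymethoxy)phenyl]lithium (not isolated) | [Li]c1ccc(OCOC)cc1OC | intermediate
14 | lithium [2-methoxy-4-(methoxymethoxy)phenyl]triisopropoxyborate (not isolated) | [Li+].CC(C)O[B-](OC(C)C)(OC(C)C)c1ccc(OCOC)cc1OC | intermediate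
15 | [2-methoxy-4-(methoxymethoxy)phenyl]boronic acid | OB(O)c1ccc(OCOC)cc1OC | intermediate
16 | (2S)-5-methoxy-2-[2-methoxy-4-(methoxymethoxy)phenyl]-7-(methoxymethoxy)-8-[(2R)-5-methyl-2-(prop-1-en-2-yl)hex-4-en-1-yl]-2,3-dihydro-4H-chromen-4-one | C=C(C)[C@H](CC=C(C)C)Cc1c(OCOC)cc(OC)c2c1O[C@H](c1ccc(OCOC)cc1OC)CC2=O | intermediate
17 | (2S)-5-methoxy-2-[2-methoxy-4-(trimethylsilyloxy)phenyl]-8-[(2R)-5-methyl-2-(prop-1-en-2-yl)hex-4-en-1-yl]-7-(trimethylsilyloxy)-2,3-dihydro-4H-chromen-4-one (not isolated) | C=C(C)[C@H](CC=C(C)C)Cc1c(O[Si](C)(C)C)cc(OC)c2c1O[C@H](c1ccc(O[Si](C)(C)C)cc1OC)CC2=O | intermediate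
18 | (2S)-2'-methoxykurarinone, (2S)-7-hydroxy-2-(4-hydroxy-2-methoxyphenyl)-5-methoxy-8-[(2R)-5-methyl-2-(prop-1-en-2-yl)hex-4-en-1-yl]-2,3-dihydro-4H-chromen-4-one | C=C(C)[C@H](CC=C(C)C)Cc1c(O)cc(OC)c2c1O[C@H](c1ccc(O)cc1OC)CC2=O | target

## Step count and least certain steps

Total step count: 10.

Longest linear sequence: 7 steps (3 → 4 → 6 → 7 → 8 → 10 → 16 → 18; steps 2, 3, 4, 5, 6, 9, 10).

**Step 3 (key step, proposed new method).** Four things may go wrong.
- The acetyl group lowers the nucleophilicity of ring A, so C–C bond formation may be slow while the amine is tied up by reversible aza-Michael addition to 2.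
- Uncatalysed addition of the phenol(ate) to free 2 would leak racemic material into the product.
- The enamine geometry or the face of protonation may be poorly controlled, because the two CH2 groups at C2'' differ only at a distance.
- A second alkylation at C6 may compete.

The fallback uses known chemistry. It sets out from 4 and comes back at 8, bypassing 6 and 7.
- Iodination (NIS, MeCN, 0 °C; C6 and C8 are again equivalent) gives 1-[2,6-dihydroxy-3-iodo-4-(methoxymethoxy)phenyl]ethanone F1.
- Methylation of the less hindered hydroxyl (MeI, K2CO3, acetone) gives 1-[2-hydroxy-3-iodo-6-methoxy-4-(methoxymethoxy)phenyl]ethanone F2.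
- Separately, commercial (±)-lavandulol is resolved by lipase-catalysed acetylation with vinyl acetate. The S-configured fraction is collected as (S)-lavandulyl acetate F3 and methanolysed (K2CO3, MeOH) to (S)-lavandulol F4. If the enzyme acylates the R alcohol instead, F4 is the alcohol left behind.
- An Appel reaction (I2, PPh3, imidazole) gives (S)-lavandulyl iodide F5, and zinc insertion (Zn, LiCl, THF) gives (S)-lavandulylzinc iodide F6.
- Negishi coupling of F6 with F2 (phenol deprotonated beforehand with NaH; Pd(OAc)2/SPhos, THF) gives 8.
- The descriptor changes from S to R only because CH2–X loses its CIP rank to the isopropenyl group when X becomes carbon.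

**Step 9.** Carbometalation may be slow, because two donor oxygens make the chromone electron-rich and the boronic acid is ortho-substituted. Protodeboronation of the electron-rich boronic acid may consume it first. Ring opening of the rhodium enolate by β-oxygen elimination, followed by reclosure, would erode the configuration at C2.

The fallback sets out from 8 and comes back at 16.
- Commercial 4-hydroxy-2-methoxybenzaldehyde is protected (MOMCl, i-Pr2NEt) to 2-methoxy-4-(methoxymethoxy)benzaldehyde F7.
- Claisen–Schmidt condensation with 8 (KOH, EtOH, rt) gives the 2'-hydroxychalcone F8.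
- NaOAc in refluxing EtOH closes ring C to a mixture of 16 and its (2R) epimer F9.
- Kinetic resolution by asymmetric transfer hydrogenation (Cp*RhCl(TsDPEN) of the matching configuration, HCO2H/Et3N, EtOAc) reduces only the 2R ketone to the (2R,4R)-cis-flavan-4-ol F10, which is far more polar and is removed by chromatography. This leaves 16.

**Step 5.** Site selectivity between the two chelated hydroxyls may be poor, since the steric difference is moderate, and over-methylation is possible.

The fallback sets out from 6 and comes back at 8. It uses the ketone itself as a tether.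
- MeOH with PPTS and molecular sieves closes the hydroxyl next to C8 onto C8'' to give the cyclic methyl ketal F11 (both ketal epimers). The only free hydroxyl is then O5–H.
- MeI/K2CO3 in DMF gives the O5-methyl ether F12.
- PPTS in aqueous acetone reopens the ketal to the keto phenol F13.
- Methylenation as in step 4 gives 8.

**Step 4.** Enolisation towards C2'' by the basic ylide would cause partial racemisation. Ring–chain tautomerism of the hydroxy ketone and poor solubility of the diphenoxide may make the reaction sluggish.

The fallback sets out from 6 and comes back at 7. It replaces the ylide by a non-basic carbon nucleophile (Peterson olefination).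
- TMSCH2MgCl/CeCl3 (excess, THF, −78 °C to 0 °C) adds to the aliphatic ketone to give the β-hydroxysilane F14 (both carbinol epimers).
- Elimination with HF·pyridine or KH gives 7.

**Step 1.** The Mannich attack may occur at the CH3 side of the ketone, methylenation may occur twice, formaldehyde may attack the trisubstituted alkene, and the product may dimerise during isolation.

The fallback sets out from 1 and comes back at 2. It fixes the regiochemistry before the C1 unit arrives.
- TMSI/(Me3Si)2NH gives the more substituted silyl enol ether F15.
- Dimethyl(methylidene)ammonium iodide gives the Mannich base F16.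
- MeI gives the quaternary salt F17.
- Aqueous NaHCO3/CH2Cl2 eliminates trimethylamine to give 2.

## Further compounds

F1 | step 3 | 1-[2,6-dihydroxy-3-iodo-4-(methoxymethoxy)phenyl]ethanone | CC(=O)c1c(O)cc(OCOC)c(I)c1O
F2 | step 3 | 1-[2-hydroxy-3-iodo-6-methoxy-4-(methoxymethoxy)phenyl]ethanone | CC(=O)c1c(OC)cc(OCOC)c(I)c1O
F3 | step 3 | (S)-lavandulyl acetate, (2S)-5-methyl-2-(prop-1-en-2-yl)hex-4-en-1-yl acetate | C=C(C)[C@H](CC=C(C)C)COC(C)=O
F4 | step 3 | (S)-lavandulol, (2S)-5-methyl-2-(prop-1-en-2-yl)hex-4-en-1-ol | C=C(C)[C@H](CC=C(C)C)CO
F5 | step 3 | (S)-lavandulyl iodide, (5S)-5-(iodomethyl)-2,6-dimethylhepta-2,6-diene | C=C(C)[C@H](CC=C(C)C)CI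
F6 | step 3 | (S)-lavandulylzinc iodide | C=C(C)[C@H](CC=C(C)C)C[Zn]I
F7 | step 9 | 2-methoxy-4-(methoxymethoxy)benzaldehyde | COCOc1ccc(C=O)c(OC)c1
F8 | step 9 | (2E)-1-{2-hydroxy-6-methoxy-4-(methoxymethoxy)-3-[(2R)-5-methyl-2-(prop-1-en-2-yl)hex-4-en-1-yl]phenyl}-3-[2-methoxy-4-(methoxymethoxy)phenyl]prop-2-en-1-one | C=C(C)[C@H](CC=C(C)C)Cc1c(O)c(C(=O)/C=C/c2ccc(OCOC)cc2OC)c(OC)cc1OCOC
F9 | step 9 | (2R) epimer of 16 | C=C(C)[C@H](CC=C(C)C)Cc1c(OCOC)cc(OC)c2c1O[C@@H](c1ccc(OCOC)cc1OC)CC2=O
F10 | step 9 | (2R,4R)-5-methoxy-2-[2-methoxy-4-(methoxymethoxy)phenyl]-7-(methoxymethoxy)-8-[(2R)-5-methyl-2-(prop-1-en-2-yl)hex-4-en-1-yl]-3,4-dihydro-2H-chromen-4-ol | C=C(C)[C@H](CC=C(C)C)Cc1c(OCOC)cc(OC)c2c1O[C@@H](c1ccc(OCOC)cc1OC)C[C@H]2O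
F11 | step 5 | 1-[(3R)-7-hydroxy-2-methoxy-5-(methoxymethoxy)-2-methyl-3-(3-methylbut-2-en-1-yl)-3,4-dihydro-2H-chromen-8-yl]ethanone (both C2 epimers) | COC1(C)Oc2c(C(C)=O)c(O)cc(OCOC)c2C[C@H]1CC=C(C)C
F12 | step 5 | 1-[(3R)-2,7-dimethoxy-5-(methoxymethoxy)-2-methyl-3-(3-methylbut-2-en-1-yl)-3,4-dihydro-2H-chromen-8-yl]ethanone (both C2 epimers) | COC1(C)Oc2c(C(C)=O)c(OC)cc(OCOC)c2C[C@H]1CC=C(C)C
F13 | step 5 | (3R)-3-{[3-acetyl-2-hydroxy-4-methoxy-6-(methoxymethoxy)phenyl]methyl}-6-methylhept-5-en-2-one | CC(=O)[C@H](CC=C(C)C)Cc1c(O)c(C(C)=O)c(OC)cc1OCOC
F14 | step 4 | 1-{2,6-dihydroxy-3-[(2R)-2-(2-hydroxy-1-trimethylsilylpropan-2-yl)-5-methylhex-4-en-1-yl]-4-(methoxymethoxy)phenyl}ethanone (both carbinol epimers) | C[Si](C)(C)CC(C)(O)[C@H](CC=C(C)C)Cc1c(O)c(C(C)=O)c(O)cc1OCOC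
F15 | step 1 | trimethyl[(6-methylhepta-2,5-dien-2-yl)oxy]silane (E/Z) | CC(O[Si](C)(C)C)=CCC=C(C)C
F16 | step 1 | 3-[(dimethylamino)methyl]-6-methylhept-5-en-2-one (racemic) | CC(=O)C(CN(C)C)CC=C(C)C
F17 | step 1 | (2-acetyl-5-methylhex-4-en-1-yl)trimethylammonium iodide (racemic) | CC(=O)C(C[N+](C)(C)C)CC=C(C)C.[I-]
A1 | alternative 1 | (2E)-1-{2,4-dihydroxy-6-methoxy-3-[(2R)-5-methyl-2-(prop-1-en-2-yl)hex-4-en-1-yl]phenyl}-3-(4-hydroxy-2-methoxyphenyl)prop-2-en-1-one | C=C(C)[C@H](CC=C(C)C)Cc1c(O)cc(OC)c(C(=O)/C=C/c2ccc(O)cc2OC)c1O
A2 | alternative 1 | (S)-lavandulyl bromide, (5S)-5-(bromomethyl)-2,6-dimethylhepta-2,6-diene | C=C(C)[C@H](CC=C(C)C)CBr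
A3 | alternative 2 | (2S)-7-hydroxy-2-(4-hydroxy-2-methoxyphenyl)-5-methoxy-8-(3-methylbut-2-en-1-yl)-2,3-dihydro-4H-chromen-4-one | CC(C)=CCc1c(O)cc(OC)c2c1O[C@H](c1ccc(O)cc1OC)CC2=O
A4 | alternative 2 | 2,2-dimethyl-3-(3-methylbut-2-en-1-yl)chroman fused at O7/C8 of the (2S)-flavanone (chroman C3 not controlled) | CC(C)=CCC1Cc2c(cc(OC)c3c2O[C@H](c2ccc(O)cc2OC)CC3=O)OC1(C)C
A5 | alternative 3 | 1-{2-hydroxy-6-methoxy-4-(methoxymethoxy)-3-[(2E)-3,5,5-trimethylhepta-2,6-dien-1-yl]phenyl}ethanone | C=CC(C)(C)C/C(C)=C/Cc1c(O)c(C(C)=O)c(OC)cc1OCOC
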